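The runs were computed from invented constants, and the scatter is random.

Decide first what you will compare: not the recipes step by step, but how long the charge has had, on average, to react.

| setting | gamma | eta | grey | blue | teal | violet |
|---|---|---|---|---|---|---|
| substrate | 0.065 M | 0.065 M | 0.065 M | 0.065 M (fed, over 12 h) | 0.065 M | 0.065 M |
| reagent | 0.0715 M | 0.036 M | 0.0715 M (in portions, 4, over 12 h) | 0.0715 M | 0.0715 M (fed, over 12 h) | 0.0715 M |
| remark | run made earlier | run made earlier | first portion at the start, last at 12 h | all else is in the flask from the start; the feed brings no volume worth counting | all else is in the flask from the start; the feed brings no volume worth counting | everything together at the start |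
| time |  |  | 15 h | 15 h | 15 h | 15 h |

gamma run (percent of the substrate charged)

| time / h | target / % | substrate / % |
|---|---|---|
| 0.833 | 23.9 | 75.4 |
| 2.50 | 49.3 | 50.2 |
| 4.00 | 61.0 | 37.9 |
| 6.00 | 70.4 | 27.5 |
| 10.0 | 80.6 | 16.5 |
| 12.0 | 82.4 | 14.1 |
| 15.0 | 86.4 | 10.8 |

eta run (percent of the substrate charged)

| time / min | target / % | substrate / % |
|---|---|---|
| 5.00 | 1.9 | 98.3 |
| 15.0 | 4.5 | 95.2 |
| 25.0 | 6.4 | 93.2 |
| 40.0 | 10.2 | 90.7 |
| 50.0 | 12.6 | 87.1 |
| 80.0 | 19.1 | 81.5 |
| 90.0 | 20.6 | 78.8 |

(standard deviation of a reading: 0.5 percentage points)

- a reading or a percentage of target counts all its forms, free or not

1. the flask with the highest amount of target, in percent of the substrate charged ("all alike" if they lie within 1.5 percentage points) (grey / blue / teal / violet / all alike)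
2. final target, as a percentage of the substrate charged, in grey
3. final target, as a percentage of the substrate charged, in blue
4. final target, as a percentage of the substrate charged, in teal
5. final target, as a percentage of the substrate charged, in violet

Go to logarithms. If substrate and reagent are lost one for one at a rate first order in each (second order overall), the logarithm of [reagent]/[substrate] climbs on a straight line. Its slope is k([reagent] − [substrate]), and that difference stays constant. The gamma reading at 6.00 h gives k = 0.00153 /M/s. The eta reading at 90.0 min, with half the reagent, gives 0.00156 /M/s, close to it.

Now the ladder, fastest rung first. The clock 1/(k[substrate]) at full charge is 2.79 h. The run leaves grey, blue and teal 3.00 h after the last addition, about one such clock at full charge. Grey's portions land 4.00 h apart, longer than that clock, so early in grey a portion has more than one clock to react before the next arrives. The feed in blue and teal lasts 12 h, longer than that spacing. Below these rungs stands a side loss: the readings at the end of gamma leave 2.80% of the substrate unaccounted for, which I read as a selectivity of 96.9%.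

In grey, blue and teal alike, the dosed charge arrives on average at the middle of the feed. So carry the mean age of the charge, the run time less the mean arrival time: 9.00 h for these flasks, and 15 h for violet. Put as the time into the straight line, it gives me conversions of 88.7% in violet and 80.7% in the dosed flasks. With the selectivity, that is 85.9% and 78.2% of target. The last charge has had less than the mean age and ageing pays less and less, so I expect the dosed figures to come out somewhat lower, but violet leads by more than the margin.

The forecast put violet highest at 86%, with grey, blue and teal at 73%, 75% and 75.3%, lower than my dosed figure, saying “Late dosing wastes reaction time because concentrations stay low”.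

The simulation gives 86.1% in violet against 72.5%, 74.9% and 74.7% in grey, blue and teal, so violet stands highest. A hidden exchange between reagent and a dormant form relaxes in grey with a half-life of 2.20 min, far below the clock. Read backwards through the line, the 22.8% of substrate left at the end of blue corresponds to an age of 7.48 h, less than the mean age.

    substrate + released group → side product (k = 6.60 × 10⁻⁵ /M/s)
    crystals ⇌ target, rate k2*(cs2 - [target]) while solid is left; crystals form when [target] > cs2 (solubility = 21.0 mM, k = 0.00130 /s)
    substrate + reagent → target + released group (k = 0.00190 /M/s)
    reagent ⇌ dormant form (K = 0.330, k = 0.00130 /s)

Take the neighbour of grey with 0.016 M of substrate: its portions arrive as in grey, so the mean age stays 9.00 h, and the line with the selectivity gives 92.0% of target. The simulation of that flask gives 92.3%.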